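**Strategy.** Locants: C3 ketone carbon, C4=C5 enone alkene, C6 lactone carbinol, C7, C8 acyloxy carbon, C9 methylene, C10 methyl carbinol. C3 and C8 lie 1,6 across the ten-membered ring, and C3 to C8 are the six ring carbons of (S)-carvone (C3–C8 is its C1–C6 bond). The medium ring is therefore hidden in a carvone-derived bicycle and the C3–C8 bond is cut last. The key step closes six-membered ring B at C9–C10 by ring-closing metathesis of a C8 vinyl group with a C3 3-methylbut-3-enyl chain. The cis C3 hydroxyl then bridges to C10, fixing its configuration, and alkoxy-radical fragmentation of C3–C8 unveils the germacranolide.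

Key step: step 5

Remark: locants follow the target throughout (C11–C13 lactone methylidene unit with C12 carbonyl and C13 =CH2; C14 methyl on C10; C15 hydroxymethyl on C4); ring A is the carvone ring C3–C4–C5–C6–C7–C8 and ring B is C3–C2–C1–C10–C9–C8; (R)-2-methylbutanoic acid is taken as commercially available, and the target is handled as the open hydroxy ketone that is drawn.

Step 1
Reactants: 1 (S)-(+)-carvone
Product: 3 trans-6-(triethylsilyloxy)carvone, via triethylsilyl dienol ether 2 (not isolated)
Conditions: LiN(i-Pr)2, Et3SiCl, THF, −78 °C; then mCPBA, NaHCO3, CH2Cl2, −20 °C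
Reagents that add atoms: chlorotriethylsilane (CC[Si](Cl)(CC)CC); 3-chloroperoxybenzoic acid (O=C(OO)c1cccc(Cl)c1)
Why: Kinetic α′-enolate silylation and Rubottom oxidation (epoxidation of the silyl enol ether, silyl shift) should put oxygen on C8; the configuration of this centre is re-set in step 2.

Step 2
Reactants: 3 trans-6-(triethylsilyloxy)carvone
Product: 4 6-(1-hydroxyethyl)-6-(triethylsilyloxy)carvone (carbinol epimers)
Conditions: LiN(i-Pr)2, THF, −78 °C; CH3CHO, −78 °C; AcOH quench
Reagents that add atoms: acetaldehyde (CC=O)
Why: Aldol addition of the tetrasubstituted α-silyloxy enolate, in which the aldehyde should approach C8 anti to the C7 isopropenyl group as in alkylations of carvone enolates, so that the C8 oxygen ends cis to the isopropenyl group.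

Step 3
Reactants: 4 6-(1-hydroxyethyl)-6-(triethylsilyloxy)carvone
Product: 6 6-vinyl-6-(triethylsilyloxy)carvone (vinyl trans to isopropenyl), via secondary mesylate 5 (not isolated)
Conditions: MeSO2Cl, Et3N, CH2Cl2, 0 °C; then DBU, toluene, 80 °C
Reagents that add atoms: none
Why: Mesylation and E2 elimination; C8 is quaternary, so only the methyl hydrogens are available and the vinyl group must form.

Step 4
Reactants: 6 6-vinyl-6-(triethylsilyloxy)carvone; 7 4-bromo-2-methylbut-1-ene
Product: 9 tertiary alcohol (C3 hydroxyl cis to the C8 silyloxy group; C3 chain cis to the C8 vinyl group), via homoallylic Grignard reagent 8 (not isolated)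
Conditions: Mg, THF, 25 °C; then 6, LaCl3·2LiCl (30 mol%), THF, −78 to 0 °C; aq. NH4Cl
Reagents that add atoms: none
Why: Lanthanum-assisted 1,2-addition of the Grignard reagent to the hindered enone carbonyl; the axial C8 silyloxy group blocks its own face, so the chain should enter anti to it (Felkin–Anh sense) and end cis to the vinyl group.

Step 5
Reactants: 9 tertiary alcohol
Product: 10 cis-fused bicyclic alcohol (ring B closed with a C9=C10 double bond)
Conditions: second-generation Grubbs catalyst RuCl2(=CHPh)(PCy3)(H2IMes) (5 mol%), CH2Cl2, 40 °C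
Reagents that add atoms: none
Why: The ruthenium alkylidene loads on one terminal alkene of 9 and closes onto the other by [2+2] cycloaddition and cycloreversion, expelling ethylene and forming the C9=C10 bond (Chauvin mechanism). The closest known reaction type is ring-closing metathesis of a tertiary allylic carbinol derivative with a 1,1-disubstituted alkene to a trisubstituted cyclohexene. It closes the six-membered carbocycle ring B (C3–C2–C1–C10–C9–C8) cis-fused to ring A, because steps 2 and 4 placed the vinyl group and the chain cis on C8 and C3. No stereocentre is formed here; the C10 configuration is set in step 6 by the C3 hydroxyl, which this closure holds across ring B from C10. The step needs chemoselectivity among four alkenes, and the substrate secures it: the isopropenyl group could only close a four-membered ring with the vinyl group or a seven-membered tetrasubstituted alkene with the chain, and the ring A trisubstituted alkene is inert. The feature exploited is the 1,6 relation of C3 and C8 across the ten-membered ring, so that a temporary C3–C8 bond turns a medium-ring closure into a cyclohexene closure.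

Step 6
Reactants: 10 cis-fused bicyclic alcohol
Product: 12 oxygen-bridged tricycle (C3–O–C10 ether; C8 silyl ether), via C9 organomercurial 11 (not isolated)
Conditions: Hg(OCOCF3)2, CH2Cl2, −20 °C; then NaBH4, aq. NaOH, 0 °C
Reagents that add atoms: none
Why: Intramolecular alkoxymercuration–demercuration (cineole-type cycloetherification); the C3 hydroxyl can only bridge to the Markovnikov carbon C10 on its own face, so the C10 oxygen ends cis to the C3 and C8 oxygens and to the C7 side chain, with the methyl group on the other face.

Step 7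
Reactants: 12 oxygen-bridged tricycle
Product: 13 bridged C8 tertiary alcohol
Conditions: Bu4NF, THF, 25 °C
Reagents that add atoms: none
Why: Fluoride desilylation of the tertiary triethylsilyl ether; nothing else in the molecule is fluoride-labile.

Step 8
Reactants: 13 bridged C8 tertiary alcohol
Product: 14 bridged C6 enone
Conditions: Rh2(cap)4 (cap = caprolactamate, 1 mol%), t-BuOOH (70% in water), K2CO3, CH2Cl2, 25 °C
Reagents that add atoms: tert-butyl hydroperoxide (CC(C)(C)OO)
Why: Allylic C–H oxidation by a tert-butylperoxyl radical chain; ring A has a single allylic methylene (C6) because C3 is quaternary, and the enone formed is deactivated.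

Step 9
Reactants: 14 bridged C6 enone
Product: 15 bridged C6 allylic alcohol (hydroxyl cis to isopropenyl)
Conditions: LiBH(s-Bu)3, THF, −78 °C
Reagents that add atoms: none
Why: 1,2-Reduction of the β,β-disubstituted enone; axial delivery is blocked by the syn-axial C8 hydroxyl, so the bulky hydride should enter equatorially and give the C6 alcohol cis to the C7 isopropenyl group.

Step 10
Reactants: 15 bridged C6 allylic alcohol
Product: 16 bridged tetraol (hydroxyls on C6/C8/C12/C15)
Conditions: SeO2 (cat.), t-BuOOH, CH2Cl2, 25 °C
Reagents that add atoms: tert-butyl hydroperoxide (CC(C)(C)OO)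
Why: Selenium dioxide allylic hydroxylation (ene reaction then [2,3]-shift) at the more substituted end of each alkene: on C4 only the C15 methyl carries hydrogen, and on C11 the C12 methyl is preferred over the C7 methine.

Step 11
Reactants: 16 bridged tetraol
Product: 17 cis-fused α-methylene lactone enal (C15 aldehyde)
Conditions: TEMPO (cat.), PhI(OAc)2, CH2Cl2, 25 °C
Reagents that add atoms: none
Why: Oxoammonium oxidation of both primary allylic alcohols; the C12 aldehyde is trapped by the cis C6 hydroxyl as a lactol that is oxidised on to the cis-fused α-methylene-γ-butyrolactone, while C15 stops at the enal and the tertiary C8 alcohol is inert.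

Step 12
Reactants: 17 lactone enal
Product: 18 lactone C15 allylic alcohol
Conditions: NaBH4, CeCl3·7H2O, MeOH, −78 °C
Reagents that add atoms: none
Why: Luche 1,2-reduction of the enal; at −78 °C the lactone carbonyl and the methylidene group should not be touched.

Step 13
Reactants: 18 lactone C15 allylic alcohol
Product: 19 lactone C15 tert-butyldimethylsilyl ether
Conditions: t-BuMe2SiCl, imidazole, DMF, 0 °C
Reagents that add atoms: tert-butylchlorodimethylsilane (CC(C)(C)[Si](C)(C)Cl)
Why: Silylation of the only primary hydroxyl; the tertiary C8 alcohol does not react under these conditions.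

Step 14
Reactants: 19 lactone C15 silyl ether
Product: 21 ten-membered hydroxy diketone (C3 enone; C8 ketone; C10 hydroxyl; 15-O-silyl), via C3 acetoxy ketal 20 (not isolated)
Conditions: PhI(OAc)2, I2, CaCO3, CH2Cl2, visible light, 0 to 25 °C; then aq. NaHCO3/Na2S2O3, wet silica
Reagents that add atoms: water (O)
Why: Alkoxy-radical fragmentation: the C8 hypoiodite gives the C8 alkoxyl radical, whose β-scission of the C3–C8 bond releases the bicyclic strain and leaves a tertiary, allylic, oxygen-stabilised C3 radical that is oxidised and trapped as the acetoxy ketal; hydrolysis gives the C3 enone and frees the bridge oxygen as the C10 hydroxyl.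

Step 15
Reactants: 21 ten-membered hydroxy diketone
Product: 22 syn-1,3-diol (C8 alcohol)
Conditions: Et2BOMe, NaBH4, THF/MeOH 4:1, −78 °C; then AcOH, MeOH
Reagents that add atoms: none
Why: Narasaka–Prasad reduction: the C10 hydroxyl and the C8 ketone form a six-membered boron chelate, and external hydride delivery should give the syn-1,3-diol, which is the required C8 configuration; the conjugated C3 ketone and the methylidene lactone are not activated.

Step 16
Reactants: 22 syn-1,3-diol; 23 (R)-2-methylbutanoic acid
Product: 24 15-O-silyl C8 ester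
Conditions: N,N′-diisopropylcarbodiimide, DMAP (cat.), CH2Cl2, 0 °C
Reagents that add atoms: none
Why: Steglich esterification of the only secondary alcohol; the tertiary C10 hydroxyl is not acylated and the acid stereocentre is carried in unchanged.

Step 17
Reactants: 24 15-O-silyl C8 ester
Product: 25 target CNP0130221.1
Conditions: HF·pyridine, THF/pyridine, 0 °C
Reagents that add atoms: none
Why: Buffered fluoride cleavage of the primary silyl ether, compatible with lactone, ester and enone.

**Compound list**

1 | (S)-(+)-carvone | CC1=CC[C@@H](CC1=O)C(C)=C | starting material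
2 | triethylsilyl dienol ether of carvone (C3–OSiEt3, C3=C8) | CC1=CC[C@H](C(C)=C)C=C1O[Si](CC)(CC)CC | intermediate
3 | trans-6-(triethylsilyloxy)carvone (C8 silyloxy trans to C7 isopropenyl) | CC1=CC[C@H](C(C)=C)[C@@H](O[Si](CC)(CC)CC)C1=O | intermediate
4 | 6-(1-hydroxyethyl)-6-(triethylsilyloxy)carvone (C8–C9 bond trans and C8–O cis to isopropenyl; C9 carbinol epimers) | CC1=CC[C@H](C(C)=C)[C@@](O[Si](CC)(CC)CC)(C(C)O)C1=O | intermediate
5 | methanesulfonate of 4 | CC1=CC[C@H](C(C)=C)[C@@](O[Si](CC)(CC)CC)(C(C)OS(C)(=O)=O)C1=O | intermediate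
6 | 6-vinyl-6-(triethylsilyloxy)carvone | CC1=CC[C@H](C(C)=C)[C@@](O[Si](CC)(CC)CC)(C=C)C1=O | intermediate
7 | 4-bromo-2-methylbut-1-ene | C=C(C)CCBr | starting material
8 | (3-methylbut-3-en-1-yl)magnesium bromide | C=C(C)CC[Mg]Br | intermediate
9 | tertiary alcohol: 3-methylbut-3-enyl and OH on C3, vinyl and OSiEt3 on C8 (the two oxygens cis, the two carbon chains cis) | CC1=CC[C@H](C(C)=C)[C@@](O[Si](CC)(CC)CC)(C=C)[C@@]1(O)CCC(C)=C | intermediate
10 | cis-fused bicyclic alcohol (ring B with C9=C10; C3–OH and C8–OSiEt3 at the ring fusion) | CC1=CC[C@H](C(C)=C)[C@@]2(O[Si](CC)(CC)CC)C=C(C)CC[C@@]12O | intermediate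
11 | C9 (trifluoroacetoxy)mercurio derivative of the bridged ether | CC1=CC[C@H](C(C)=C)[C@@]2(O[Si](CC)(CC)CC)[C@@H]([Hg]OC(=O)C(F)(F)F)[C@@]3(C)CC[C@@]12O3 | intermediate
12 | oxygen-bridged tricycle (C3–O–C10 ether, C8–OSiEt3) | CC1=CC[C@H](C(C)=C)[C@@]2(O[Si](CC)(CC)CC)C[C@@]3(C)CC[C@@]12O3 | intermediate
13 | bridged C8 tertiary alcohol | CC1=CC[C@H](C(C)=C)[C@@]2(O)C[C@@]3(C)CC[C@@]12O3 | intermediate
14 | bridged C6 enone | CC1=CC(=O)[C@H](C(C)=C)[C@@]2(O)C[C@@]3(C)CC[C@@]12O3 | intermediate
15 | bridged C6 allylic alcohol (OH cis to isopropenyl) | CC1=C[C@H](O)[C@H](C(C)=C)[C@@]2(O)C[C@@]3(C)CC[C@@]12O3 | intermediate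
16 | bridged tetraol (C6, C8, C12, C15 hydroxyls) | OCC1=C[C@H](O)[C@H](C(=C)CO)[C@@]2(O)C[C@@]3(C)CC[C@@]12O3 | intermediate
17 | cis-fused α-methylene lactone with C15 aldehyde | O=CC1=C[C@@H]2OC(=O)C(=C)[C@@H]2[C@@]3(O)C[C@@]4(C)CC[C@@]13O4 | intermediate
18 | lactone with C15 hydroxyl | OCC1=C[C@@H]2OC(=O)C(=C)[C@@H]2[C@@]3(O)C[C@@]4(C)CC[C@@]13O4 | intermediate
19 | lactone with C15 tert-butyldimethylsilyl ether | CC(C)(C)[Si](C)(C)OCC1=C[C@@H]2OC(=O)C(=C)[C@@H]2[C@@]3(O)C[C@@]4(C)CC[C@@]13O4 | intermediate
20 | C3 acetoxy ketal of the ten-membered ring (3,10-oxygen bridge, C8 ketone; C3 epimers) | C=C1C(=O)O[C@H]2/C=C(/CO[Si](C)(C)C(C)(C)C)C3(OC(C)=O)CC[C@@](C)(O3)CC(=O)[C@@H]12 | intermediate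
21 | ten-membered hydroxy diketone (C3 enone, C8 ketone, C10–OH, 15-O-silyl) | C=C1C(=O)O[C@H]2/C=C(/CO[Si](C)(C)C(C)(C)C)C(=O)CC[C@@](C)(O)CC(=O)[C@@H]12 | intermediate
22 | C8 alcohol (syn to C10–OH) | C=C1C(=O)O[C@H]2/C=C(/CO[Si](C)(C)C(C)(C)C)C(=O)CC[C@@](C)(O)C[C@@H](O)[C@@H]12 | intermediate
23 | (R)-2-methylbutanoic acid | CC[C@@H](C)C(=O)O | starting material
24 | 15-O-silyl C8 (R)-2-methylbutanoate | C=C1C(=O)O[C@H]2/C=C(/CO[Si](C)(C)C(C)(C)C)C(=O)CC[C@@](C)(O)C[C@@H](OC(=O)[C@H](C)CC)[C@@H]12 | intermediate
25 | CNP0130221.1 | C=C1C(=O)O[C@H]2/C=C(/CO)C(=O)CC[C@@](C)(O)C[C@@H](OC(=O)[C@H](C)CC)[C@@H]12 | target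

**Step count.** Total: 17 steps. Longest linear sequence: 17 steps, from (S)-carvone.

**Steps most likely to fail**

- Step 2. Deprotonation may occur at the vinylogous C6 position, the silyl group may shift to the new alkoxide, and the crowded aldolate may revert. Fallback: from 3, the lithium enolate (LiN(i-Pr)2, THF, −78 °C) is added in a conjugate sense to phenyl vinyl sulfoxide to give the C8 2-(phenylsulfinyl)ethyl ketone F1. Heating F1 in toluene at 110 °C with CaCO3 expels benzenesulfenic acid by syn-elimination and returns to 6.
- Step 8. Hydrogen abstraction may compete at the C7 methine or the methyl groups of the isopropenyl unit, and over-oxidation is possible. Fallback: from 13, sensitised photooxygenation (O2, tetraphenylporphyrin, light, CH2Cl2) as a Schenck ene reaction should give the C4 tertiary allylic hydroperoxide F2 with the alkene moved to C5=C6. Allylic hydroperoxide rearrangement on standing in chloroform should move the peroxide to C6, giving the C6 secondary hydroperoxide F3. Dehydration of F3 with Ac2O and pyridine returns to 14.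
- Step 15. Facial selectivity in the flexible ten-membered ring may be poor, and base may trigger retro-aldol cleavage or lactone elimination. Fallback: from 21, hydroxyl-directed anti reduction with Me4NBH(OAc)3 in MeCN/AcOH at −30 °C should give the C8-epimeric alcohol F4. F4 is esterified with 23 under Mitsunobu conditions (PPh3, diisopropyl azodicarboxylate, THF) with inversion, returning to 24.

**Further compounds**

F1 | step 2 | 6-[2-(phenylsulfinyl)ethyl]-6-(triethylsilyloxy)carvone | CC1=CC[C@H](C(C)=C)[C@@](O[Si](CC)(CC)CC)(CCS(=O)c2ccccc2)C1=O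
F2 | step 8 | C4 tertiary allylic hydroperoxide of the bridged alcohol (C5=C6) | C[C@@]1(OO)C=C[C@H](C(C)=C)[C@@]2(O)C[C@@]3(C)CC[C@@]12O3
F3 | step 8 | C6 secondary allylic hydroperoxide of the bridged alcohol (C4=C5) | CC1=C[C@H](OO)[C@H](C(C)=C)[C@@]2(O)C[C@@]3(C)CC[C@@]12O3
F4 | step 15 | C8-epimeric alcohol (anti to C10–OH) | C=C1C(=O)O[C@H]2/C=C(/CO[Si](C)(C)C(C)(C)C)C(=O)CC[C@@](C)(O)C[C@H](O)[C@@H]12
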